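## Retrosynthetic overview

1. The target comes from tetraol 24 by regioselective acetylation through a cyclic orthoacetate; 24 comes from cyclohexene 23 by hydroxyl-directed dihydroxylation; ring A and its quaternary carbon bearing CH2OAc come from an Ireland–Claisen ring contraction of the 6-vinyl δ-lactone 19.
2. Key disconnection (two C–C bonds at once): in the tricyclo[2.2.1.0^{2,6}]heptane, the cyclopropane CH is bonded to the ring-fusion carbon that carries CH2OAc, and the cyclopropane C–CH3 is bonded to the CH–OAc carbon. Both of these carbons hang from the same quaternary apex. This 1,3-pair flanking a cis-disubstituted cyclopropane is the retron for a radical cascade: α-ester radical → tethered cyclopropene C=C → cyclopropyl radical → aldehyde.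
3. The cascade precursor 15 is an open-chain bromo ester/aldehyde with one quaternary centre. It is assembled on the temporary γ-lactone 9 (from methyl 3,3-dimethylpent-4-enoate) by two enolate alkylations, the first with the (R)-cyclopropenylmethyl iodide 5 (from propyne and ethyl diazoacetate).
4. Ring order: cyclopropene (step 1); temporary γ-lactone (step 5); cyclopropane plus both five-membered rings of the nortricyclene (step 11); temporary δ-lactone (step 12); ring A (step 13).

Key step: step 11

Assumption: propyne, ethyl diazoacetate and methyl 3,3-dimethylpent-4-enoate are bought; the carbon α to the tert-butyl ester in 14–19 may be either epimer (the one expected is drawn for 16–19) because step 13 erases it.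

## Route

Step 1
Reactants: 1 propyne; 2 ethyl diazoacetate
Product: 3 ethyl (R)-2-methylcycloprop-2-ene-1-carboxylate
Conditions: Rh2(OAc)(DPTI)3 (DPTI = 4,5-diphenyl-1-triflylimidazolidin-2-onate, 0.5 mol%), excess 1, CH2Cl2, 0 °C, slow addition of 2
Reagents that add atoms: none
Why: Enantioselective [2+1] cyclopropenation of a terminal alkyne by a chiral dirhodium carbenoid; the ligand antipode is chosen to give the (R)-ester, and this single stereocentre later decides which cyclopropene carbon meets which reacting centre.

Step 2
Reactants: 3 ethyl (R)-2-methylcycloprop-2-ene-1-carboxylate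
Product: 4 (R)-(2-methylcycloprop-2-en-1-yl)methanol
Conditions: iBu2AlH, Et2O, −78 → 0 °C
Reagents that add atoms: none
Why: Hydride reduction of an ester to the primary alcohol, which should leave the strained alkene and the stereocentre untouched.

Step 3
Reactants: 4 (R)-(2-methylcycloprop-2-en-1-yl)methanol
Product: 5 (R)-3-(iodomethyl)-1-methylcyclopropene
Conditions: PPh3, I2, imidazole, CH2Cl2, 0 °C; used at once as a cold solution
Reagents that add atoms: iodine, II
Why: Appel-type iodination by SN2 displacement of the alkoxyphosphonium group at the primary carbon, under cold non-ionising conditions so that the cyclopropenylcarbinyl system should not ring-expand.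

Step 4
Reactants: 6 methyl 3,3-dimethylpent-4-enoate
Product: 7 methyl 3,3-dimethyl-4-oxobutanoate
Conditions: O3, CH2Cl2/MeOH, −78 °C; then Me2S
Reagents that add atoms: ozone, [O-][O+]=O
Why: Ozonolysis with reductive work-up cleaves the terminal alkene to a non-enolisable aldehyde.

Step 5
Reactants: 7 methyl 3,3-dimethyl-4-oxobutanoate
Product: 9 (S)-5-ethenyl-4,4-dimethyloxolan-2-one, via hydroxy ester 8 (not isolated)
Conditions: Zn(CH=CH2)2 (from CH2=CHMgBr and ZnCl2), (−)-3-exo-(dimethylamino)isoborneol (10 mol%), toluene, 0 °C; aq. NH4Cl; then PPTS (cat.), PhH, 60 °C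
Reagents that add atoms: divinylzinc, C=C[Zn]C=C
Why: Amino-alcohol-catalysed enantioselective addition of a vinylzinc reagent to the Si face of the aldehyde should set the (S)-carbinol, and the γ-hydroxy ester then lactonises.

Step 6
Reactants: 9 (S)-5-ethenyl-4,4-dimethyloxolan-2-one; 5 (R)-3-(iodomethyl)-1-methylcyclopropene
Product: 10 (5S)-5-ethenyl-4,4-dimethyl-3-{[(1R)-2-methylcycloprop-2-en-1-yl]methyl}oxolan-2-one (both C3 epimers)
Conditions: LiN(iPr)2, THF/DMPU, −78 °C; then 5, −78 → −30 °C
Reagents that add atoms: none
Why: SN2 alkylation of the lactone enolate; the new α-centre need not be controlled because it is enolised again in step 7.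

Step 7
Reactants: 10 (5S)-5-ethenyl-4,4-dimethyl-3-{[(1R)-2-methylcycloprop-2-en-1-yl]methyl}oxolan-2-one
Product: 11 tert-butyl 2-[(3S,5S)-5-ethenyl-4,4-dimethyl-3-{[(1R)-2-methylcycloprop-2-en-1-yl]methyl}-2-oxooxolan-3-yl]acetate
Conditions: LiN(iPr)2, THF/DMPU, −78 °C; then BrCH2CO2tBu, −78 → −40 °C
Reagents that add atoms: tert-butyl bromoacetate, CC(C)(C)OC(=O)CBr
Why: Second lactone enolate alkylation forms the quaternary centre; the reactive bromoacetate should enter trans to the γ-vinyl group, whose face is screened by the pseudoaxial β-methyl, leaving the cyclopropenylmethyl arm cis to vinyl.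

Step 8
Reactants: 11 tert-butyl 2-[(3S,5S)-5-ethenyl-4,4-dimethyl-3-{[(1R)-2-methylcycloprop-2-en-1-yl]methyl}-2-oxooxolan-3-yl]acetate
Product: 13 tert-butyl 5-(tert-butyldimethylsilyloxy)-3-[methoxy(methyl)carbamoyl]-4,4-dimethyl-3-{[(1R)-2-methylcycloprop-2-en-1-yl]methyl}hept-6-enoate (configuration as in 11), via hydroxy Weinreb amide 12 (not isolated)
Conditions: MeNH(OMe)·HCl, AlMe3, CH2Cl2, 0 °C → rt; then 2,6-lutidine, tBuMe2SiOTf, −78 → 0 °C
Reagents that add atoms: N,O-dimethylhydroxylamine hydrochloride, CNOC.Cl; tert-butyldimethylsilyl triflate, CC(C)(C)[Si](C)(C)OS(=O)(=O)C(F)(F)F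
Why: Aluminium-amide aminolysis (Weinreb) opens the lactone while the hindered tert-butyl ester should not react, and immediate silylation of the freed alkoxide prevents relactonisation; no stereocentre is touched.

Step 9
Reactants: 13 the Weinreb amide silyl ether
Product: 14 the 2-bromo derivative of 13 (both epimers at CHBr)
Conditions: LiN(iPr)2, THF, −78 °C; then BrCCl2CCl2Br
Reagents that add atoms: 1,2-dibromotetrachloroethane, ClC(Cl)(Br)C(Cl)(Cl)Br
Why: Bromination of the tert-butyl ester enolate with a positive-bromine donor; the CHBr centre is a mixture, which does not matter because it becomes a planar radical.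

Step 10
Reactants: 14 the α-bromo ester Weinreb amide
Product: 15 tert-butyl 2-bromo-5-(tert-butyldimethylsilyloxy)-3-formyl-4,4-dimethyl-3-{[(1R)-2-methylcycloprop-2-en-1-yl]methyl}hept-6-enoate
Conditions: iBu2AlH, THF, −78 °C; Rochelle salt work-up
Reagents that add atoms: none
Why: Weinreb amide reduction stops at the aldehyde through the chelated tetrahedral intermediate, and the tert-butyl ester and the C–Br bond should survive at −78 °C.

Step 11
Reactants: 15 the bromo ester aldehyde
Product: 17 tert-butyl 7-hydroxy-1-methyl-4-[(3S)-3-(tert-butyldimethylsilyloxy)-2-methylpent-4-en-2-yl]tricyclo[2.2.1.0^{2,6}]heptane-3-carboxylate (hydroxyl turned toward the CH2 bridge; ester on the side of the carbinol bridge), via diethylborinate 16 (not isolated)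
Conditions: Bu3SnH (1.2 equiv, syringe pump), Et3B (2 equiv), trace air, PhH (0.01 M), 25 °C; then aq. NH4Cl
Reagents that add atoms: none
Why: Proposed new method: Bu3Sn• abstracts bromine to give an electrophilic α-ester radical that adds 5-exo-trig to the CH carbon of the tethered strained cyclopropene, and the resulting tertiary cyclopropyl σ-radical, held under the formyl group, adds 5-exo-trig to the aldehyde carbon; the alkoxy radical is captured at oxygen by Et3B before it can fragment, and the expelled ethyl radical regenerates Bu3Sn• from Bu3SnH. The closest known reaction types are tin-hydride tandem 5-exo cyclisations of α-ester radicals, radical additions to cyclopropenes and borane-trapped radical cyclisations onto aldehydes. Both five-membered rings of the tricycloheptane close in the 5-exo mode and the cyclopropene becomes the cyclopropane. The two bonds must form on the cyclopropene face that carries the CH2 tether, so the three cyclopropane carbons are fixed relative to the quaternary apex, and the matched (R)-cyclopropene/quaternary-centre pairing puts the CH carbon under the radical and the C–CH3 carbon under the aldehyde. The ester-bearing carbon should form with the CO2tBu group turned away from the CMe2 arm, that is toward the formyl group (it is erased in step 13 anyway), and this ester then makes the aldehyde oxygen point toward the CH2 bridge in the second closure, which sets the carbinol centre. The step needs attack on the cyclopropene rather than on the vinyl group (secured by the extra strain release) and on its CH rather than its C–CH3 carbon (secured by sterics and by formation of the tertiary radical), and bromine abstraction must outrun stannyl addition to the cyclopropene (the reason for bromide rather than selenide).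

Step 12
Reactants: 17 the tricyclic hydroxy ester
Product: 19 δ-lactone between the ester carbon and the allylic oxygen (6-ethenyl-5,5-dimethyloxan-2-one ring fused to the tricycloheptane; free carbinol), via diol ester 18 (not isolated)
Conditions: Bu4NF, THF, 0 °C → rt; then KOtBu (0.2 equiv), THF, rt
Reagents that add atoms: none
Why: Fluoride desilylation followed by alkoxide-mediated intramolecular transesterification (loss of tert-butoxide) should give the six-membered lactone, while the carbinol oxygen points away from the ester and cannot lactonise.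

Step 13
Reactants: 19 the δ-lactone
Product: 22 tetracyclic hydroxy acid (ring A as 4,4-dimethylcyclohexene fused to the tricycloheptane; CO2H on the new quaternary ring-fusion carbon), via silyl ketene acetal 20 (not isolated), via silyl ester 21 (not isolated)
Conditions: KN(SiMe3)2 (2.5 equiv), Me3SiCl (3 equiv), THF, −78 °C; then toluene, 110 °C; then dilute aq. citric acid
Reagents that add atoms: none
Why: Ireland–Claisen ring contraction of a 6-vinyl δ-lactone ([3,3], boat-like): enolisation erases the CH(ester) centre of step 11, and the quaternary carbon then forms suprafacially on the lactone face that carries the vinyl group, which is the side of the carbinol bridge, so the chirality of the step-5 carbinol is transferred while ring A closes.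

Step 14
Reactants: 22 the hydroxy acid
Product: 23 the corresponding diol (CH2OH on the quaternary carbon; ring A alkene retained)
Conditions: LiAlH4, THF, 0 °C → reflux
Reagents that add atoms: none
Why: Hydride reduction of the hindered carboxylic acid to the neopentyl-type primary alcohol; no stereocentre changes.

Step 15
Reactants: 23 the alkene diol
Product: 24 the tetraol (cis-diol on ring A, syn to CH2OH)
Conditions: OsO4 (1.05 equiv), TMEDA (1.1 equiv), CH2Cl2, −78 °C; then aq. Na2SO3, THF, 40 °C
Reagents that add atoms: osmium tetroxide, O=[Os](=O)(=O)=O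
Why: Hydrogen-bond-directed (Donohoe) syn-dihydroxylation: the pseudoaxial CH2OH should deliver OsO4·TMEDA to its own face of the ring A alkene, the other face being blocked by the axial carbinol bridge, which sets both new carbinol centres.

Step 16
Reactants: 24 the tetraol
Product: 26 the cyclic methyl orthoacetate of the cis-diol with the primary and the bridge hydroxyls acetylated, via orthoester diol 25 (not isolated)
Conditions: MeC(OMe)3 (1.2 equiv), PPTS (cat.), CH2Cl2, rt; then Et3N, Ac2O, DMAP, rt
Reagents that add atoms: trimethyl orthoacetate, COC(C)(OC)OC; acetic anhydride, CC(=O)OC(C)=O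
Why: Orthoester exchange ties up only the cis-vicinal diol as a five-membered ring, and DMAP-catalysed acylation then esterifies the primary and the hindered secondary alcohol under basic conditions that the orthoester tolerates.

Step 17
Reactants: 26 the orthoester diacetate
Product: 27 target triacetate CNP0197219.1
Conditions: PPTS (cat.), THF/H2O, 0 °C → rt
Reagents that add atoms: water, O
Why: Mild acid hydrolysis of a cyclic orthoester on a cyclohexane cis-diol opens to the axial acetate and the equatorial alcohol (the known regiochemistry of this opening), which should put the acetate on the carbon next to CH2 and leave the hydroxyl next to CMe2 free.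

## Compound list

1 | propyne | CC#C | starting material
2 | ethyl diazoacetate | CCOC(=O)C=[N+]=[N-] | starting material
3 | ethyl (R)-2-methylcycloprop-2-ene-1-carboxylate | CCOC(=O)[C@@H]1C=C1C | intermediate
4 | (R)-(2-methylcycloprop-2-en-1-yl)methanol | OC[C@@H]1C=C1C | intermediate
5 | (R)-3-(iodomethyl)-1-methylcyclopropene | IC[C@@H]1C=C1C | intermediate
6 | methyl 3,3-dimethylpent-4-enoate | COC(=O)CC(C)(C)C=C | starting material
7 | methyl 3,3-dimethyl-4-oxobutanoate | COC(=O)CC(C)(C)C=O | intermediate
8 | methyl (S)-4-hydroxy-3,3-dimethylhex-5-enoate (not isolated) | COC(=O)CC(C)(C)[C@@H](O)C=C | intermediate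
9 | (S)-5-ethenyl-4,4-dimethyloxolan-2-one | O=C1CC(C)(C)[C@H](C=C)O1 | intermediate
10 | (5S)-5-ethenyl-4,4-dimethyl-3-{[(1R)-2-methylcycloprop-2-en-1-yl]methyl}oxolan-2-one, C3 epimers | O=C1C(C[C@@H]2C=C2C)C(C)(C)[C@H](C=C)O1 | intermediate
11 | tert-butyl 2-[(3S,5S)-5-ethenyl-4,4-dimethyl-3-{[(1R)-2-methylcycloprop-2-en-1-yl]methyl}-2-oxooxolan-3-yl]acetate | O=C1[C@](CC(=O)OC(C)(C)C)(C[C@@H]2C=C2C)C(C)(C)[C@H](C=C)O1 | intermediate
12 | ring-opened hydroxy Weinreb amide of 11 (not isolated) | CON(C)C(=O)[C@](CC(=O)OC(C)(C)C)(C[C@@H]1C=C1C)C(C)(C)[C@@H](O)C=C | intermediate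
13 | Weinreb amide tert-butyldimethylsilyl ether | CON(C)C(=O)[C@](CC(=O)OC(C)(C)C)(C[C@@H]1C=C1C)C(C)(C)[C@H](C=C)O[Si](C)(C)C(C)(C)C | intermediate
14 | α-bromo tert-butyl ester Weinreb amide, CHBr epimers | CON(C)C(=O)[C@](C(Br)C(=O)OC(C)(C)C)(C[C@@H]1C=C1C)C(C)(C)[C@H](C=C)O[Si](C)(C)C(C)(C)C | intermediate
15 | α-bromo ester aldehyde (cascade substrate), CHBr epimers | O=C[C@](C(Br)C(=O)OC(C)(C)C)(C[C@@H]1C=C1C)C(C)(C)[C@H](C=C)O[Si](C)(C)C(C)(C)C | intermediate
16 | diethylborinate of 17 (not isolated) | CC(C)(C)OC(=O)[C@@H]1[C@H]2[C@H]3C[C@]1(C(C)(C)[C@H](C=C)O[Si](C)(C)C(C)(C)C)[C@H](OB(CC)CC)[C@@]23C | intermediate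
17 | tert-butyl 7-hydroxy-1-methyl-4-[(3S)-3-(tert-butyldimethylsilyloxy)-2-methylpent-4-en-2-yl]tricyclo[2.2.1.0^{2,6}]heptane-3-carboxylate | CC(C)(C)OC(=O)[C@@H]1[C@H]2[C@H]3C[C@]1(C(C)(C)[C@H](C=C)O[Si](C)(C)C(C)(C)C)[C@H](O)[C@@]23C | intermediate
18 | desilylated diol ester (not isolated) | CC(C)(C)OC(=O)[C@@H]1[C@H]2[C@H]3C[C@]1(C(C)(C)[C@H](C=C)O)[C@H](O)[C@@]23C | intermediate
19 | 6-vinyl δ-lactone fused to the tricycloheptane, free carbinol | O=C1O[C@@H](C=C)C(C)(C)[C@]23C[C@@H]4[C@H]([C@@H]12)[C@]4(C)[C@H]3O | intermediate
20 | bis-silyl ketene acetal (not isolated) | C[Si](C)(C)OC1=C2[C@H]3[C@H]4C[C@]2(C(C)(C)[C@H](C=C)O1)[C@H](O[Si](C)(C)C)[C@@]34C | intermediate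
21 | rearranged trimethylsilyl ester, silyl ether (not isolated) | C[Si](C)(C)OC(=O)[C@]12CC=CC(C)(C)[C@]13C[C@@H]1[C@H]2[C@]1(C)[C@H]3O[Si](C)(C)C | intermediate
22 | tetracyclic hydroxy acid with ring A alkene | OC(=O)[C@]12CC=CC(C)(C)[C@]13C[C@@H]1[C@H]2[C@]1(C)[C@H]3O | intermediate
23 | tetracyclic alkene diol | OC[C@]12CC=CC(C)(C)[C@]13C[C@@H]1[C@H]2[C@]1(C)[C@H]3O | intermediate
24 | tetraol | OC[C@]12C[C@H](O)[C@H](O)C(C)(C)[C@]13C[C@@H]1[C@H]2[C@]1(C)[C@H]3O | intermediate
25 | cyclic methyl orthoacetate diol (not isolated; orthoester carbon unassigned) | OC[C@]12C[C@@H]3OC(C)(OC)O[C@@H]3C(C)(C)[C@]14C[C@@H]5[C@H]2[C@]5(C)[C@H]4O | intermediate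
26 | cyclic methyl orthoacetate diacetate (orthoester carbon unassigned) | CC(=O)OC[C@]12C[C@@H]3OC(C)(OC)O[C@@H]3C(C)(C)[C@]14C[C@@H]5[C@H]2[C@]5(C)[C@H]4OC(C)=O | intermediate
27 | CNP0197219.1 | CC(=O)OC[C@]12C[C@H](OC(C)=O)[C@H](O)C(C)(C)[C@]13C[C@@H]1[C@H]2[C@]1(C)[C@H]3OC(C)=O | target

## Step count and risks

Total step count: 17. Longest linear sequence: 15 steps (steps 1–3, then 6–17).

Steps most likely to fail:

Step 11 (proposed new method). What may go wrong: the cyclopropyl radical may take hydrogen from the stannane before it reaches the aldehyde, the alkoxy radical may fragment before it is trapped, or tin and ethyl radicals may add to the cyclopropene. The fallback separates the two bond formations and makes the second one polar, using known reaction types. It sets out from 13: LiN(iPr)2 then I2 should give the α-iodo ester Weinreb amide F1, and iBu2AlH the iodo aldehyde F2. Et3B/air without any hydride then triggers an iodine-atom-transfer 5-exo cyclisation onto the cyclopropene to give the bicyclic cyclopropyl iodide F3. SmI2 in THF closes the last bond as an intramolecular Barbier addition of the cyclopropyl iodide to the aldehyde, and the route is rejoined at 17.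

Step 6. What may go wrong: ring expansion or ionisation of the cyclopropenylmethyl iodide and ene-type self-reaction of the unprotected cyclopropene may outrun a slow substitution by the hindered lactone enolate. The fallback uses a silyl-stabilised cyclopropene that is unmasked after the coupling. It sets out from 2 and 9: cyclopropenation of 1-(trimethylsilyl)propyne with 2 under the catalyst of step 1 should give the silyl cyclopropene ester F4 (same sense of chirality as 3), iBu2AlH the alcohol F5, and PPh3/I2/imidazole the iodide F6. Alkylation of the enolate of 9 with F6 gives the silylated lactone F7, and Bu4NF removes the vinylic silyl group to rejoin the route at 10.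

Step 8. What may go wrong: the aminolysis may reverse by relactonisation (strong gem-dialkyl effect) before the alkoxide is silylated, or the aluminium amide may attack the tert-butyl ester. The fallback reaches the aldehyde by reduction and oxidation instead of through an amide. It sets out from 11: LiBH4 should reduce the lactone to the diol F8 with the tert-butyl ester intact, and tBuMe2SiOTf/2,6-lutidine gives the bis-silyl ether F9. LiN(iPr)2 then BrCCl2CCl2Br gives the bromo ester F10, and HF·pyridine removes the primary silyl group selectively to give the alcohol F11. Dess–Martin periodinane then rejoins the route at 15.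

Further compounds
F1 | step 11 | α-iodo tert-butyl ester Weinreb amide | CON(C)C(=O)[C@](C(I)C(=O)OC(C)(C)C)(C[C@@H]1C=C1C)C(C)(C)[C@H](C=C)O[Si](C)(C)C(C)(C)C
F2 | step 11 | α-iodo ester aldehyde | O=C[C@](C(I)C(=O)OC(C)(C)C)(C[C@@H]1C=C1C)C(C)(C)[C@H](C=C)O[Si](C)(C)C(C)(C)C
F3 | step 11 | bicyclo[3.1.0]hexane cyclopropyl iodide aldehyde (C–I centre unassigned) | CC(C)(C)OC(=O)[C@@H]1[C@H]2[C@@H](C[C@@]1(C=O)C(C)(C)[C@H](C=C)O[Si](C)(C)C(C)(C)C)C2(C)I
F4 | step 6 | ethyl 2-methyl-3-(trimethylsilyl)cycloprop-2-ene-1-carboxylate | CCOC(=O)[C@@H]1C([Si](C)(C)C)=C1C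
F5 | step 6 | [2-methyl-3-(trimethylsilyl)cycloprop-2-en-1-yl]methanol | OC[C@@H]1C([Si](C)(C)C)=C1C
F6 | step 6 | 3-(iodomethyl)-1-methyl-2-(trimethylsilyl)cyclopropene | IC[C@@H]1C([Si](C)(C)C)=C1C
F7 | step 6 | silylated analogue of lactone 10 | O=C1C(C[C@@H]2C([Si](C)(C)C)=C2C)C(C)(C)[C@H](C=C)O1
F8 | step 8 | diol tert-butyl ester from reduction of 11 | OC[C@](CC(=O)OC(C)(C)C)(C[C@@H]1C=C1C)C(C)(C)[C@H](C=C)O
F9 | step 8 | bis(tert-butyldimethylsilyl) ether of F8 | CC(C)(C)[Si](C)(C)OC[C@](CC(=O)OC(C)(C)C)(C[C@@H]1C=C1C)C(C)(C)[C@H](C=C)O[Si](C)(C)C(C)(C)C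
F10 | step 8 | α-bromo ester of F9 | CC(C)(C)[Si](C)(C)OC[C@](C(Br)C(=O)OC(C)(C)C)(C[C@@H]1C=C1C)C(C)(C)[C@H](C=C)O[Si](C)(C)C(C)(C)C
F11 | step 8 | primary alcohol from selective desilylation of F10 | OC[C@](C(Br)C(=O)OC(C)(C)C)(C[C@@H]1C=C1C)C(C)(C)[C@H](C=C)O[Si](C)(C)C(C)(C)C
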